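## The problem

The target 13 is an unsymmetrical dihydrochalcone dimer: two 3-aryl-1-(2,4-dihydroxyphenyl)propan-1-one units are joined through their distal rings, the para-phenylene ring B and the 1,3,4-trisubstituted ring C, by one diaryl ether oxygen. It has four benzene rings and no stereocentre, so the task is one of regiochemistry and functional-group tolerance, and no stereocentre is available to control another. The hard bond is the ether: ring C carries a free hydroxyl ortho to the ether oxygen (C3–OH, C4–OAr) and only an alkyl chain para to it (C1), so it is an unactivated catechol mono-aryl ether for which SNAr has no electron-withdrawing group to lean on and copper-mediated coupling needs the two catechol oxygens told apart by protection. The two aroylethyl arms are identical, which invites a two-directional finish. Each arm ends in a resorcinol ketone (ring A) that is electron-rich, easily oxidised and open to further electrophilic substitution, and with five free phenols in 13 the closing steps should not oxidise and should not need a forcing global deprotection. The enabling feature is ring C itself: chain on C1, hydroxyl on C3 and aryloxy on C4 is the pattern of a 2-aryloxy-5-alkylcyclohex-2-enone (ketone carbon to C3, aryloxy carbon to C4, enone C5 to C1). A β-keto ester and an enal assemble that ring in one operation, with the two ring C oxygens different from the start. The only stereocentre that appears anywhere is C5 of this cyclohexenone; it controls nothing and vanishes on aromatisation.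

## Retrosynthesis

**13 to 11 and 12.** Both ring A–carbonyl bonds are cut, leading to diacid 11 and two molecules of resorcinol 12. Cutting inside the three-carbon arms instead (a chalcone-type condensation) would need protected resorcinol methyl ketones, a dialdehyde, a hydrogenation and a deprotection. The chosen cut removes two rings and four of the five phenols at once and uses ring A as an unmodified commodity. The forward reaction must acylate 12 twice at C4 and leave the activated ring C of 11 alone.

**11 to 10.** The two carboxylic acids are traced back to the methyl esters of 10. Free acids would consume base in the etherification and quench the amine catalyst of the annulation, so the arms travel as esters and are opened only when needed. The forward step is a plain saponification in the presence of one phenol.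

**10 to 9.** Ring C is taken back by two hydrogens to cyclohexenone 9. This trades the difficult aryl–oxygen bond for an enol ether, and the "phenol" oxygen becomes a ketone that cannot be confused with the ether oxygen. The forward step must dehydrogenate one ring without touching the esters or iodinating the new phenol.

**9 to 3 and 6.** The ring C bonds C1–C2 and C4–C5 (target numbering) are cut, giving aryloxy keto ester 3 and enal 6 via the open-chain adduct 7 and the ring-closed ester 8. Other pairs of ring bonds would demand reagents already carrying two of the three substituents in fixed relation. This pair lets each fragment carry one arm at its final length and oxidation level, with the tert-butyl ester as a traceless activating group. The forward reaction needs conjugate addition at the doubly activated carbon of 3, aldol closure from the aryloxy methylene, and loss of the tert-butyl ester.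

**3 to 1 and 2.** The ether C–O bond is cut at the sp3 carbon, giving phenol 1 and chloro keto ester 2, both commercial. This is the point of the plan: the diaryl ether oxygen is installed by an SN2 displacement instead of an aryl–oxygen coupling. The forward step must favour O-alkylation by the phenoxide over self-condensation of 2.

**6 to 4 and 5.** The C4=C5 double bond of 6 is cut to methyl pent-4-enoate 4 and (E)-but-2-enal 5. Cross-metathesis gives the enal in one step from two cheap liquids. It must be E-selective and must suppress homodimerisation of 4.

## Roads not taken

**Alternative 1:** The cut goes through ring B instead of ring C. Its C2–C3 and C4–C5 bonds are broken, leaving methyl coumalate A2 as a four-carbon diene and the ethynyl ether A3 of eugenol A4 as the two-carbon partner that already carries the ether oxygen. In the forward sense an inverse-demand [4+2] cycloaddition and decarboxylative retro-[4+2] would give methyl 4-(4-allyl-2-methoxyphenoxy)benzoate A1. The ester ends para to the aryloxy group because the nucleophilic terminal carbon of the ynol ether bonds to C6 of the pyranone.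
- Merits: ring C and its oxygen pattern are bought with A4, regiochemistry is set by polarity, and aromatisation is built into the key step. On that last point it is better than the chosen plan, which needs a separate dehydrogenation (step 4).
- Weak points: A3 is a labile aryl ynol ether that takes two operations to make from the phenol. A1 carries two different handles of the wrong length, a one-carbon ester on ring B and an allyl group on ring C. Each arm then needs its own chain adjustment, the two-directional end game is lost, and a methyl ether must still be cleaved late.
- Comparison: the chosen plan answers with both arms delivered identical, at final length and oxidation level, and with no O-methyl group to remove.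

**Alternative 2:** The cut removes both rings A. Their C1–C2 and C5–C6 bonds are broken, leading to bis-ynone A6 and two equivalents of 1,3-dimethoxy-1-(trimethylsilyloxy)buta-1,3-diene A7. Forward, a twofold Diels–Alder addition to the terminal ynones, loss of the acetal alkoxy group and desilylation would give the bis(2-hydroxy-4-methoxyphenyl) diketone A5.
- Merits: the ketene acetal carbon necessarily ends ortho to the acyl group, so the 2,4-dioxygenation of ring A is unambiguous and no Lewis acid meets ring C. In this respect it is more secure than step 6 of the chosen plan.
- Weak points: it leaves the diaryl ether unsolved, since A6 would itself have to come from a diaryl ether diacid of the kind of 11 by amide formation and alkynylation. Terminal ynones polymerise readily, two cycloadditions must both succeed, three methyl ethers remain to be cleaved, and a ring is built that is available in bulk as 12.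
- Comparison: the chosen plan relies on the well-established C4 preference of resorcinol acylation and saves several steps.

**Alternative 3:** Both bonds at each ketone carbonyl are cut, four in all, leading to diyne A9, two molecules of 1-iodo-2,4-dimethoxybenzene A10 and two of carbon monoxide A11. Forward, a twofold carbonylative Sonogashira coupling (PdCl2(PPh3)2/CuI) would give the bis-ynone pentamethyl ether A8. Hydrogenation of both triple bonds and cleavage of five methyl ethers would follow.
- Merits: four carbon–carbon bonds in one step, all rings purchased, and high convergence. The ether of A9 can be made by SNAr on a formyl-activated fluoroarene, so the overall count is comparable to the chosen plan and possibly one step shorter.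
- Weak points: direct coupling without carbonyl insertion and oxidative homocoupling of the diyne compete, and on a diyne every defect counts twice. A toxic gas is needed. The route ends in a fivefold demethylation by a strong Lewis acid on a diketone, the kind of forcing global deprotection the target argues against. The ortho-hydroxy diaryl ether is not created but imported as a protected guaiacol.
- Comparison: against comparable length, the chosen plan offers freedom from protecting groups, a last step that releases the free polyphenol directly, and ring C oxygens that are differentiated by construction.

Key step: step 3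

## Route

Assumption: the ring stereocentre created in step 3 is erased in step 4, so the amine catalyst is used as the racemate (either pure enantiomer would serve equally) and 7, 8 and 9 are racemic, 7 and 8 as diastereomer mixtures.

Step 1
Reactants: 1 methyl 3-(4-hydroxyphenyl)propanoate; 2 tert-butyl 4-chloro-3-oxobutanoate
Product: 3 tert-butyl 4-[4-(3-methoxy-3-oxopropyl)phenoxy]-3-oxobutanoate
Conditions: NaH (2.2 equiv), THF, 0 °C; 2 added slowly, rt to 50 °C; then 1 M HCl
Reagents that add atoms: none
Why: Williamson ether synthesis at a primary sp3 carbon; the second equivalent of NaH holds 2 as its stabilised keto ester enolate, a much poorer nucleophile than the sodium phenoxide of 1, so SN2 etherification should outrun self-alkylation. This two-equivalent protocol is the usual entry to 4-alkoxy- and 4-aryloxy-3-oxobutanoates, and the remote methyl ester is inert to both anions.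

Step 2
Reactants: 4 methyl pent-4-enoate; 5 (E)-but-2-enal
Product: 6 methyl (E)-6-oxohex-4-enoate
Conditions: second-generation Grubbs catalyst (H2IMes)(PCy3)Cl2Ru=CHPh (2.5 mol%), 5 (5 equiv), CH2Cl2, 40 °C
Reagents that add atoms: none
Why: Olefin cross-metathesis of a terminal alkene with an excess of an electron-poor enal that does not homodimerise; propene leaves as a gas and the conjugated product should form as the thermodynamically preferred E isomer.

Step 3
Reactants: 3 tert-butyl 4-[4-(3-methoxy-3-oxopropyl)phenoxy]-3-oxobutanoate; 6 methyl (E)-6-oxohex-4-enoate
Product: 9 methyl 3-[4-[[4-(3-methoxy-3-oxopropyl)-6-oxocyclohex-1-en-1-yl]oxy]phenyl]propanoate (racemic), via open-chain Michael adduct 7 (not isolated), via cyclohexenone tert-butyl ester 8 (not isolated)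
Conditions: rac-2-[diphenyl(trimethylsilyloxy)methyl]pyrrolidine (10 mol%), PhCO2H (10 mol%), toluene, rt; then p-TsOH·H2O (20 mol%), toluene, 80 °C
Reagents that add atoms: none
Why: The secondary amine condenses with enal 6 to an iminium ion whose bulky diphenyl(silyloxy)methyl group shields the iminium carbon, so the doubly activated C2 of keto ester 3 adds at the β-carbon (Michael addition) and hydrolysis of the resulting enamine returns the catalyst and leaves adduct 7. Acid then enolises the ketone toward the aryloxy-bearing methylene, which attacks the freed aldehyde in a favoured 6-(enolendo)-exo-trig aldol closure; dehydration gives enone 8, and ring C is closed through its C1–C2 (Michael) and C4–C5 (aldol) bonds. At 80 °C the same acid cleaves the tert-butyl ester to 2-methylpropene and a β-keto acid that loses carbon dioxide, giving 9. The closest known reaction type is the amine-catalysed Michael addition of tert-butyl β-keto esters to enals followed by acid-induced aldol condensation and decarboxylation to 5-substituted cyclohex-2-enones; a heteroatom-substituted γ-methylene acting as aldol donor has precedent in the corresponding annulations of 4-halo-3-oxobutanoates. The one new stereocentre (the ring carbon bearing the propanoate chain) is formed in the Michael step without control because the catalyst is racemic, which is intended since step 4 makes that carbon sp2. Two selectivities are needed: conjugate instead of carbonyl addition, secured by the hindered iminium ion, and the correct donor and acceptor sites, secured by acidity (only C2 between the two carbonyls is deprotonated under amine catalysis) and by ring size (the other aldol pairings among ketone, aldehyde and their enols would close four-membered rings, and the ester carbonyls are not electrophilic enough under these conditions). The aryl enol ether of 9 should survive the acid because protonation at its β-carbon would place a cation next to the ketone carbonyl.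

Step 4
Reactants: 9 methyl 3-[4-[[4-(3-methoxy-3-oxopropyl)-6-oxocyclohex-1-en-1-yl]oxy]phenyl]propanoate
Product: 10 methyl 3-[4-[2-hydroxy-4-(3-methoxy-3-oxopropyl)phenoxy]phenyl]propanoate
Conditions: I2 (20 mol%), DMSO, 90 °C
Reagents that add atoms: none
Why: Iodine-catalysed dehydrogenative aromatisation of a cyclohexenone: iodination at C6, the only enolisable α-position, and loss of hydrogen iodide introduce the second ring double bond, tautomerisation gives the phenol, and DMSO reoxidises iodide to I2. Compound 9 is the aryl ether of a cyclohexane-1,2-dione enol, the oxidation level from which this reagent pair is known to deliver catechol derivatives; esters and the diaryl ether are inert.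

Step 5
Reactants: 10 methyl 3-[4-[2-hydroxy-4-(3-methoxy-3-oxopropyl)phenoxy]phenyl]propanoate
Product: 11 3-[4-[4-(2-carboxyethyl)-2-hydroxyphenoxy]phenyl]propanoic acid
Conditions: LiOH·H2O (6 equiv), THF/H2O, rt; then 1 M HCl
Reagents that add atoms: lithium hydroxide, [Li+].[OH-]
Why: Saponification of two unhindered methyl esters; the phenoxide formed in base and the diaryl ether are unaffected, and acidification should return the diacid.

Step 6
Reactants: 11 3-[4-[4-(2-carboxyethyl)-2-hydroxyphenoxy]phenyl]propanoic acid; 12 resorcinol
Product: 13 1-(2,4-dihydroxyphenyl)-3-[4-[4-[3-(2,4-dihydroxyphenyl)-3-oxopropyl]-2-hydroxyphenoxy]phenyl]propan-1-one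
Conditions: 12 (6 equiv), BF3·OEt2 (neat), 85 °C; then H2O
Reagents that add atoms: none
Why: Nencki-type Friedel–Crafts C-acylation: BF3 activates each carboxylic acid, which acylates resorcinol at C4 (para to one hydroxyl, ortho to the other) directly or by O-acylation and Fries migration, and the chelated ortho-hydroxy ketone is deactivated toward a second acylation. This is the standard protecting-group-free route to 2,4-dihydroxyphenyl ketones, including dihydrochalcones made from hydroxylated 3-arylpropanoic acids; the large excess of the far more nucleophilic resorcinol should outcompete ring C.

## Compound list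

1 | methyl 3-(4-hydroxyphenyl)propanoate | COC(=O)CCc1ccc(O)cc1 | starting material
2 | tert-butyl 4-chloro-3-oxobutanoate | CC(C)(C)OC(=O)CC(=O)CCl | starting material
3 | tert-butyl 4-[4-(3-methoxy-3-oxopropyl)phenoxy]-3-oxobutanoate | COC(=O)CCc1ccc(OCC(=O)CC(=O)OC(C)(C)C)cc1 | intermediate
4 | methyl pent-4-enoate | COC(=O)CCC=C | starting material
5 | (E)-but-2-enal (crotonaldehyde) | C/C=C/C=O | starting material
6 | methyl (E)-6-oxohex-4-enoate | COC(=O)CC/C=C/C=O | intermediate
7 | 1-tert-butyl 6-methyl 2-[2-[4-(3-methoxy-3-oxopropyl)phenoxy]acetyl]-3-(2-oxoethyl)hexanedioate (racemic, diastereomer mixture) | COC(=O)CCc1ccc(OCC(=O)C(C(=O)OC(C)(C)C)C(CC=O)CCC(=O)OC)cc1 | intermediate (not isolated)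
8 | tert-butyl 3-[4-(3-methoxy-3-oxopropyl)phenoxy]-6-(3-methoxy-3-oxopropyl)-2-oxocyclohex-3-ene-1-carboxylate (racemic, diastereomer mixture) | COC(=O)CCC1CC=C(Oc2ccc(CCC(=O)OC)cc2)C(=O)C1C(=O)OC(C)(C)C | intermediate (not isolated)
9 | methyl 3-[4-[[4-(3-methoxy-3-oxopropyl)-6-oxocyclohex-1-en-1-yl]oxy]phenyl]propanoate (racemic) | COC(=O)CCC1CC=C(Oc2ccc(CCC(=O)OC)cc2)C(=O)C1 | intermediate
10 | methyl 3-[4-[2-hydroxy-4-(3-methoxy-3-oxopropyl)phenoxy]phenyl]propanoate | COC(=O)CCc1ccc(Oc2ccc(CCC(=O)OC)cc2O)cc1 | intermediate
11 | 3-[4-[4-(2-carboxyethyl)-2-hydroxyphenoxy]phenyl]propanoic acid | OC(=O)CCc1ccc(Oc2ccc(CCC(=O)O)cc2O)cc1 | intermediate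
12 | resorcinol (benzene-1,3-diol) | Oc1cccc(O)c1 | starting material
13 | 1-(2,4-dihydroxyphenyl)-3-[4-[4-[3-(2,4-dihydroxyphenyl)-3-oxopropyl]-2-hydroxyphenoxy]phenyl]propan-1-one | O=C(CCc1ccc(Oc2ccc(CCC(=O)c3ccc(O)cc3O)cc2O)cc1)c1ccc(O)cc1O | target

## Step count and risks

Total step count: 6. Longest linear sequence: 5 (steps 1, 3, 4, 5, 6); step 2 supplies the second fragment.

**Step 3 (key step).**
- What may go wrong: carbonyl (1,2-) addition of 3 to the enal followed by oxa-electrocyclisation instead of conjugate addition; ring–chain closure of the adduct to a lactol that resists the aldol step; a second Michael addition at C2; slow acid hydrolysis of the aryl enol ether by the water released in the condensation.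
- Fallback: take the aryloxy group out of the annulation. Starting from enal 6, the same amine-catalysed Michael addition, aldol condensation and decarboxylation is run with commercial tert-butyl 3-oxobutanoate, the parent case of this reaction type, to give methyl 3-(5-oxocyclohex-3-en-1-yl)propanoate F1. Nucleophilic (Weitz–Scheffer) epoxidation (H2O2, cat. NaOH, MeOH, 0 °C) would give methyl 3-(5-oxo-7-oxabicyclo[4.1.0]heptan-3-yl)propanoate F2. Phenol 1 (Cs2CO3 0.2 equiv, DMF, 60 °C) then opens the epoxide at the carbon α to the ketone and the β-hydroxy ketone dehydrates, which rejoins the route at cyclohexenone 9. The ring C bonds and the ring closure are unchanged; only the ether bond, still made at an sp3 carbon, moves behind the annulation.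

**Step 6.**
- What may go wrong: intramolecular acylation onto the activated ring C (closure of a five-membered ketone ring para to its hydroxyl); incomplete second acylation; O-acylation without Fries migration; minor attack at C2 of resorcinol. All would give polar mixtures that are hard to separate.
- Fallback: from diacid 11, acylate 1,3-dimethoxybenzene instead, using (CF3CO)2O with catalytic H3PO4 at rt. The mixed anhydride is formed under conditions that also mask the ring C hydroxyl as its trifluoroacetate until aqueous work-up, and the arene can react only at C4. This should give 1-(2,4-dimethoxyphenyl)-3-[4-[4-[3-(2,4-dimethoxyphenyl)-3-oxopropyl]-2-hydroxyphenoxy]phenyl]propan-1-one F3. Cleavage of the four methyl ethers with BBr3 (CH2Cl2, −78 °C to rt), which leaves diaryl ethers intact, returns to 13.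

**Step 4.**
- What may go wrong: electrophilic iodination of the newly formed electron-rich phenol (para to the hydroxyl); Kornblum-type oxygenation at C6 instead of elimination; acid-promoted cleavage of the enol ether by the hydrogen iodide formed.
- Fallback: from 9, switch from halogen-mediated chemistry to palladium-catalysed aerobic dehydrogenation (Pd(OCOCF3)2 5 mol%, 2-(dimethylamino)pyridine, p-TsOH, O2 1 atm, DMSO, 80 °C). A divalent palladium enolate undergoes β-hydride elimination and the dienone tautomerises, giving 10 directly with no electrophilic halogen in the flask. No new compound is involved.

**Step 1.**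
- What may go wrong: self-alkylation and condensation of the enolate of 2; sluggish displacement on the enolised chloride, leading to incomplete conversion.
- Fallback: build the keto ester from the aryloxyacetic acid instead. From phenol 1, alkylation with tert-butyl bromoacetate (K2CO3, acetone) gives tert-butyl 2-[4-(3-methoxy-3-oxopropyl)phenoxy]acetate F4. CF3CO2H in CH2Cl2 frees 2-[4-(3-methoxy-3-oxopropyl)phenoxy]acetic acid F5. Activation with 1,1'-carbonyldiimidazole and decarboxylative Claisen condensation with the magnesium salt of mono-tert-butyl malonate (potassium 3-tert-butoxy-3-oxopropanoate, MgCl2, Et3N, THF) returns to keto ester 3.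

## Further compounds

F1 | step 3 | methyl 3-(5-oxocyclohex-3-en-1-yl)propanoate (racemic) | COC(=O)CCC1CC=CC(=O)C1
F2 | step 3 | methyl 3-(5-oxo-7-oxabicyclo[4.1.0]heptan-3-yl)propanoate (racemic, diastereomer mixture) | COC(=O)CCC1CC2OC2C(=O)C1
F3 | step 6 | 1-(2,4-dimethoxyphenyl)-3-[4-[4-[3-(2,4-dimethoxyphenyl)-3-oxopropyl]-2-hydroxyphenoxy]phenyl]propan-1-one | COc1ccc(C(=O)CCc2ccc(Oc3ccc(CCC(=O)c4ccc(OC)cc4OC)cc3O)cc2)c(OC)c1
F0 | step 4 | none | none
F4 | step 1 | tert-butyl 2-[4-(3-methoxy-3-oxopropyl)phenoxy]acetate | COC(=O)CCc1ccc(OCC(=O)OC(C)(C)C)cc1
F5 | step 1 | 2-[4-(3-methoxy-3-oxopropyl)phenoxy]acetic acid | COC(=O)CCc1ccc(OCC(=O)O)cc1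
A1 | alternative 1 | methyl 4-(4-allyl-2-methoxyphenoxy)benzoate | COC(=O)c1ccc(Oc2ccc(CC=C)cc2OC)cc1
A2 | alternative 1 | methyl coumalate (methyl 2-oxo-2H-pyran-5-carboxylate) | COC(=O)C1=COC(=O)C=C1
A3 | alternative 1 | 4-allyl-1-(ethynyloxy)-2-methoxybenzene | C#COc1ccc(CC=C)cc1OC
A4 | alternative 1 | eugenol (4-allyl-2-methoxyphenol) | C=CCc1ccc(O)c(OC)c1
A5 | alternative 2 | 1-(2-hydroxy-4-methoxyphenyl)-3-[4-[4-[3-(2-hydroxy-4-methoxyphenyl)-3-oxopropyl]-2-methoxyphenoxy]phenyl]propan-1-one | COc1ccc(C(=O)CCc2ccc(Oc3ccc(CCC(=O)c4ccc(OC)cc4O)cc3OC)cc2)c(O)c1
A6 | alternative 2 | 5-[4-[2-methoxy-4-(3-oxopent-4-yn-1-yl)phenoxy]phenyl]pent-1-yn-3-one | C#CC(=O)CCc1ccc(Oc2ccc(CCC(=O)C#C)cc2OC)cc1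
A7 | alternative 2 | 1,3-dimethoxy-1-(trimethylsilyloxy)buta-1,3-diene | COC(=C)C=C(OC)O[Si](C)(C)C
A8 | alternative 3 | 1-(2,4-dimethoxyphenyl)-3-[4-[4-[3-(2,4-dimethoxyphenyl)-3-oxoprop-1-yn-1-yl]-2-methoxyphenoxy]phenyl]prop-2-yn-1-one | COc1ccc(C(=O)C#Cc2ccc(Oc3ccc(C#CC(=O)c4ccc(OC)cc4OC)cc3OC)cc2)c(OC)c1
A9 | alternative 3 | 4-ethynyl-1-(4-ethynylphenoxy)-2-methoxybenzene | C#Cc1ccc(Oc2ccc(C#C)cc2OC)cc1
A10 | alternative 3 | 1-iodo-2,4-dimethoxybenzene | COc1ccc(I)c(OC)c1
A11 | alternative 3 | carbon monoxide | [C-]#[O+]
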